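**Assumption:** the target is read as the 9‑O‑(E)‑caffeate of (−)‑lariciresinol, (2R,3S,4S) on the oxolane ring (2,3‑trans, 3,4‑cis); lignan locants are used below (C7–C9 for the aryl‑bearing half, C7'–C9' for the benzyl‑bearing half).

## Retrosynthetic overview

1. Target ⇒ (−)‑lariciresinol + caffeic acid: last‑step Mitsunobu acylation of the only aliphatic OH (C9), no protecting groups.
2. (−)‑Lariciresinol ⇒ O,O'‑dibenzyl‑(−)‑pinoresinol: one hydrogenolysis removes both benzyl groups and opens ring B at C7'–O (either benzylic C–O of the C2‑symmetric furofuran gives the same product).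
3. Furofuran ⇒ acyclic epoxy cinnamyl ether, both rings in one flask: Cp2TiCl epoxide opening and 5‑exo radical cyclization close ring A (C8–C8'), then iodine‑triggered radical–polar crossover closes ring B (C9–O–C7'). The single C7 centre sets C8, C8' and C7'.
4. Epoxy ether ⇒ erythro epoxy alcohol (Sharpless kinetic resolution) + cinnamyl bromide, both from one racemic aryl vinyl carbinol (O‑benzylvanillin + vinylmagnesium bromide).
5. Ring order: ring A (C–C), then ring B (C–O) in the same operation; ring B is later reopened reductively, leaving the oxolane of the target.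

## Route

**Step 1**
Reactants: 1 4‑(benzyloxy)‑3‑methoxybenzaldehyde; 2 vinylmagnesium bromide
Product: 3 rac‑1‑[4‑(benzyloxy)‑3‑methoxyphenyl]prop‑2‑en‑1‑ol
Conditions: 2 (1.2 equiv), THF, 0 °C → rt; then H2O
Reagents that add atoms: none
Why: Grignard 1,2‑addition to the aldehyde gives the racemic allylic alcohol, which needs no stereocontrol because step 3 resolves it.

**Step 2**
Reactants: 3 rac‑1‑[4‑(benzyloxy)‑3‑methoxyphenyl]prop‑2‑en‑1‑ol
Product: 4 (E)‑4‑(benzyloxy)‑3‑methoxycinnamyl bromide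
Conditions: PBr3 (0.4 equiv), Et2O, −10 → 0 °C, 30 min; used crude at once
Reagents that add atoms: phosphorus tribromide, BrP(Br)Br
Why: Bromination with allylic transposition (SN1/SN2' through the p‑alkoxy‑stabilised allyl cation) gives the conjugated (E)‑cinnamyl bromide, and because the carbinol centre is destroyed, racemic 3 or the unreacted (S)‑enantiomer of 3 recovered from step 3 serves equally.

**Step 3**
Reactants: 3 rac‑1‑[4‑(benzyloxy)‑3‑methoxyphenyl]prop‑2‑en‑1‑ol
Product: 5 (S)‑[4‑(benzyloxy)‑3‑methoxyphenyl][(2R)‑oxiran‑2‑yl]methanol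
Conditions: Ti(OiPr)4 (0.15 equiv), L‑(+)‑diisopropyl tartrate (0.18 equiv), t‑BuOOH (0.45 equiv, anhydrous), 4 Å MS, CH2Cl2, −20 °C; chromatography from unreacted (S)‑enantiomer of 3
Reagents that add atoms: tert‑butyl hydroperoxide, CC(C)(C)OO
Why: Sharpless kinetic resolution (asymmetric epoxidation) with L‑(+)‑DIPT epoxidises the (R)‑enantiomer of 3 much faster and erythro‑selectively, so the C7 centre, the only one carried through to the target, is set by catalyst control below 50% conversion, while the epoxide carbon later becomes a planar radical and need not be controlled.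

**Step 4**
Reactants: 5 (S)‑[4‑(benzyloxy)‑3‑methoxyphenyl][(2R)‑oxiran‑2‑yl]methanol; 4 (E)‑4‑(benzyloxy)‑3‑methoxycinnamyl bromide
Product: 6 (2R)‑2‑{(S)‑[4‑(benzyloxy)‑3‑methoxyphenyl][(2E)‑3‑[4‑(benzyloxy)‑3‑methoxyphenyl]prop‑2‑enyloxy]methyl}oxirane
Conditions: NaH (1.2 equiv), 4 (1.3 equiv), Bu4NI (0.1 equiv), THF–DMF 4:1, 0 °C → rt
Reagents that add atoms: none
Why: Williamson etherification (SN2) of the sodium alkoxide with the reactive primary allylic bromide at 0 °C outruns Payne rearrangement, and C7 keeps its configuration because only the O–H bond reacts.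

**Step 5 (key step)**
Reactants: 6 (2R)‑2‑{(S)‑[4‑(benzyloxy)‑3‑methoxyphenyl][(2E)‑3‑[4‑(benzyloxy)‑3‑methoxyphenyl]prop‑2‑enyloxy]methyl}oxirane
Product: 9 O,O'‑dibenzyl‑(−)‑pinoresinol, via cyclized benzylic radical 7 (not isolated), via benzylic iodide 8 (not isolated)
Conditions: Cp2TiCl2 (2.2 equiv), Zn dust, THF, rt (green Cp2TiCl, decanted from Zn), added over 1 h to 6 in THF, rt; then I2 (1.5 equiv), rt → 50 °C, 2 h; aq. Na2S2O3/NaHCO3
Reagents that add atoms: none
Why: Nugent–RajanBabu reductive epoxide opening by trivalent titanium gives the secondary C8 radical bearing the C9 titanium alkoxide, which closes ring A by 5‑exo‑trig radical cyclization through a chair‑like Beckwith–Houk transition state with the C7 aryl group pseudo‑equatorial (2,3‑trans and 3,4‑cis, so (R)‑C7 sets C8 and C8' as S,S), and iodination of the benzylic radical (or its benzyl–titanium form) gives an iodide that the cis‑disposed alkoxide displaces through the p‑alkoxybenzyl cation (radical–polar crossover, Williamson‑type etherification) to close ring B with the aryl group exo.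

**Step 6**
Reactants: 9 O,O'‑dibenzyl‑(−)‑pinoresinol
Product: 10 (−)‑lariciresinol
Conditions: H2 (1 atm), Pd/C (10 wt% Pd), EtOAc–EtOH 1:1, rt; followed by HPLC and stopped at maximum 10
Reagents that add atoms: none
Why: Catalytic hydrogenolysis cleaves the two aryl benzyl ethers and then one benzylic C–O bond of the strained C2‑symmetric furofuran (either gives the same product), turning C7' into the benzyl CH2 and freeing the C9 hydroxyl without touching C7, C8 or C8', and the monocyclic product reacts more slowly, so the reaction can be stopped there.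

**Step 7**
Reactants: 10 (−)‑lariciresinol; 11 (E)‑caffeic acid
Product: 12 (−)‑lariciresinol 9‑O‑(E)‑caffeate (target CNP0132883.1)
Conditions: 11 (1.5 equiv), PPh3 (1.5 equiv), THF, 0 °C; DIAD (1.5 equiv) dropwise, 0 °C → rt
Reagents that add atoms: none
Why: Mitsunobu esterification is chemoselective because the carboxylic acid is the only pronucleophile acidic enough for the PPh3–DIAD betaine and only the aliphatic C9–OH forms an alkoxyphosphonium ion, so the ester forms at the non‑stereogenic CH2 with the four phenols free, the (E)‑alkene intact and all three stereocentres untouched.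

## Compound list

1 | 4‑(benzyloxy)‑3‑methoxybenzaldehyde (O‑benzylvanillin) | COc1cc(C=O)ccc1OCc1ccccc1 | starting material
2 | vinylmagnesium bromide | C=C[Mg]Br | starting material
3 | rac‑1‑[4‑(benzyloxy)‑3‑methoxyphenyl]prop‑2‑en‑1‑ol | C=CC(O)c1ccc(OCc2ccccc2)c(OC)c1 | intermediate
4 | 1‑(benzyloxy)‑4‑[(1E)‑3‑bromoprop‑1‑en‑1‑yl]‑2‑methoxybenzene | COc1cc(/C=C/CBr)ccc1OCc1ccccc1 | intermediate
5 | (S)‑[4‑(benzyloxy)‑3‑methoxyphenyl][(2R)‑oxiran‑2‑yl]methanol (erythro) | O[C@@H](c1ccc(OCc2ccccc2)c(OC)c1)[C@H]1CO1 | intermediate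
6 | (2R)‑2‑{(S)‑[4‑(benzyloxy)‑3‑methoxyphenyl][(2E)‑3‑[4‑(benzyloxy)‑3‑methoxyphenyl]prop‑2‑enyloxy]methyl}oxirane | COc1cc(/C=C/CO[C@@H](c2ccc(OCc3ccccc3)c(OC)c2)[C@H]2CO2)ccc1OCc1ccccc1 | intermediate
7 | (2R,3S,4S)‑oxolane benzylic radical: 2‑aryl, 3‑CH2O–TiCp2Cl, 4‑(aryl)CH• (aryl = 4‑benzyloxy‑3‑methoxyphenyl) | COc1cc([CH][C@@H]2CO[C@@H](c3ccc(OCc4ccccc4)c(OC)c3)[C@@H]2CO[Ti](Cl)(C2C=CC=C2)C2C=CC=C2)ccc1OCc1ccccc1 | intermediate (not isolated)
8 | (2R,3S,4S)‑oxolane benzylic iodide: as 7 with 4‑(aryl)CHI, both C7' epimers | COc1cc(C(I)[C@@H]2CO[C@@H](c3ccc(OCc4ccccc4)c(OC)c3)[C@@H]2CO[Ti](Cl)(C2C=CC=C2)C2C=CC=C2)ccc1OCc1ccccc1 | intermediate (not isolated)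
9 | (3R,3aS,6R,6aS)‑3,6‑bis[4‑(benzyloxy)‑3‑methoxyphenyl]‑1,3,3a,4,6,6a‑hexahydrofuro[3,4‑c]furan (O,O'‑dibenzyl‑(−)‑pinoresinol) | COc1cc(ccc1OCc1ccccc1)[C@H]2[C@@H]3CO[C@H]([C@@H]3CO2)c2ccc(OCc3ccccc3)c(OC)c2 | intermediate
10 | 4‑[(2R,3S,4S)‑4‑(4‑hydroxy‑3‑methoxybenzyl)‑3‑(hydroxymethyl)oxolan‑2‑yl]‑2‑methoxyphenol ((−)‑lariciresinol) | COc1cc(C[C@@H]2CO[C@@H](c3ccc(O)c(OC)c3)[C@@H]2CO)ccc1O | intermediate
11 | (E)‑3‑(3,4‑dihydroxyphenyl)prop‑2‑enoic acid (caffeic acid) | OC(=O)/C=C/c1ccc(O)c(O)c1 | starting material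
12 | [(2R,3S,4S)‑2‑(4‑hydroxy‑3‑methoxyphenyl)‑4‑(4‑hydroxy‑3‑methoxybenzyl)oxolan‑3‑yl]methyl (E)‑3‑(3,4‑dihydroxyphenyl)prop‑2‑enoate | COc1cc(C[C@@H]2CO[C@@H](c3ccc(O)c(OC)c3)[C@@H]2COC(=O)/C=C/c2ccc(O)c(O)c2)ccc1O | target

## Step count

Total steps: 7. Longest linear sequence: 6 (steps 1, 3, 4, 5, 6, 7); step 2 is a one‑step side branch from 3.

## Three steps most likely to fail, with fallbacks

**Step 5 (one‑flask bicyclization).** Risks are reduction or β‑elimination of the C8 radical before cyclization, minor ring‑A diastereomers, and failure of the iodine‑triggered ring‑B closure (elimination to a styrene). The fallback changes from bicyclization to monocyclization. It sets out from 6: the Cp2TiCl cyclization is run with protic termination (Cp2TiCl, THF, rt, then dilute aqueous acid) so that only ring A forms, giving O,O'‑dibenzyl‑(−)‑lariciresinol F1. Brief hydrogenolysis of its two benzyl ethers (H2, Pd/C, EtOAc) then returns to the route at 10, bypassing 9.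

**Step 6 (hydrogenolysis selectivity).** The risk is over‑reduction to the ring‑opened diol (secoisolariciresinol) or a mixture with unopened furofuran. The fallback replaces surface hydrogenolysis of the ring by ionic hydrogenation with a limiting hydride. It sets out from 9: transfer hydrogenolysis (Pd/C, 1,4‑cyclohexadiene, EtOH, rt) removes only the benzyl ethers to give (−)‑pinoresinol F2. Then Et3SiH (1.1 equiv) and BF3·OEt2 in CH2Cl2 at −40 °C ionise one benzylic C–O bond to the p‑hydroxybenzyl cation (quinone methide), which is captured by hydride; the single equivalent of silane limits the second opening. This returns at 10.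

**Step 7 (unprotected Mitsunobu).** Risks are low conversion at the β‑branched primary alcohol and competing phenol alkylation. The fallback builds the cinnamoyl unit on the alcohol instead of coupling a preformed acid. It sets out from 10: Meldrum's acid (1.05 equiv, toluene, 85 °C) acylates the aliphatic hydroxyl to give (−)‑lariciresinol 9‑O‑(hydrogen malonate) F3. Knoevenagel–Doebner condensation with 3,4‑dihydroxybenzaldehyde (pyridine, cat. piperidine, 50 °C), with loss of CO2, gives the (E)‑caffeate directly and returns at 12.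

## Further compounds

F1 | step 5 | [(2R,3S,4S)‑2‑[4‑(benzyloxy)‑3‑methoxyphenyl]‑4‑[4‑(benzyloxy)‑3‑methoxybenzyl]oxolan‑3‑yl]methanol (O,O'‑dibenzyl‑(−)‑lariciresinol) | COc1cc(C[C@@H]2CO[C@@H](c3ccc(OCc4ccccc4)c(OC)c3)[C@@H]2CO)ccc1OCc1ccccc1
F2 | step 6 | 4,4'‑[(3R,3aS,6R,6aS)‑hexahydrofuro[3,4‑c]furan‑3,6‑diyl]bis(2‑methoxyphenol) ((−)‑pinoresinol) | COc1cc(ccc1O)[C@H]2[C@@H]3CO[C@H]([C@@H]3CO2)c2ccc(O)c(OC)c2
F3 | step 7 | 3‑{[(2R,3S,4S)‑2‑(4‑hydroxy‑3‑methoxyphenyl)‑4‑(4‑hydroxy‑3‑methoxybenzyl)oxolan‑3‑yl]methoxy}‑3‑oxopropanoic acid | COc1cc(C[C@@H]2CO[C@@H](c3ccc(O)c(OC)c3)[C@@H]2COC(=O)CC(=O)O)ccc1O
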